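**Plan**

- Retrosynthesis: the side chain is cut at C12–C13 (B-alkyl Suzuki coupling) and at C11=C12 (methylenation of a C9 aldehyde). The decalin is then cut at the two ring bonds C5–C10 and C8–C9 (intramolecular Diels–Alder), and the open chain at C5=C6 (Horner–Wadsworth–Emmons) and C1–C2 (vinylogous aldol), back to (R)-pantolactone.
- Enabling feature: ring B is bracketed by the bonds C5–C10 and C8–C9, and C1–C4 (CH2, the two cis-diol carbons, the gem-dimethyl carbon) is a four-carbon tether between a C5–C8 diene and a C9=C10 dienophile.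
- Forward: pantolactone is opened to a C2 aldehyde, C1 and C9–C11 are added, and the diol is tied up as the acetonide. C5 is turned into the 2-silyloxydiene and rings A and B close in one step. The C7 oxygen is then exchanged for the C7=C8 olefin, the C13–C16 unit is joined, and deprotection and acetylation finish.
- Stereochemistry: C3 comes from pantolactone and C2 from Felkin addition to the α-silyloxy aldehyde. C5, C9 and C10 come from the cycloaddition (olefin geometry plus the acetonide on the tether), and 13E from the vinyl iodide.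

Key step: step 11

Remark: atom numbers are those of the labdane skeleton (C1–C10 decalin, C11–C16 side chain) in all intermediates; (E)-3-iodobut-2-en-1-ol is assumed to be purchasable.

**Route**

Step 1
Reactants: 1 (R)-pantolactone
Product: 2 (2R)-2,4-dihydroxy-N-methoxy-N,3,3-trimethylbutanamide
Conditions: MeNH(OMe)·HCl, Me3Al, CH2Cl2, 0 °C → rt; Rochelle salt work-up; used crude at once
Reagents that add atoms: N,O-dimethylhydroxylamine hydrochloride, CNOC.Cl
Why: Weinreb aminolysis of the lactone by the aluminium amide opens the ring at the acyl carbon without touching the carbinol centre, leaving C2 at the acyl oxidation level and both hydroxyls free.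

Step 2
Reactants: 2 (2R)-2,4-dihydroxy-N-methoxy-N,3,3-trimethylbutanamide
Product: 4 (2R)-4-(tert-butyldiphenylsilyloxy)-N-methoxy-N,3,3-trimethyl-2-(triethylsilyloxy)butanamide, via mono-TBDPS ether 3 (not isolated)
Conditions: TBDPSCl (1.05 equiv), imidazole, DMF, 0 °C → rt; then TESCl, rt
Reagents that add atoms: tert-butyl(chloro)diphenylsilane, CC(C)(C)[Si](Cl)(c1ccccc1)c1ccccc1; chlorotriethylsilane, CC[Si](Cl)(CC)CC
Why: Sequential silyl ether formation, in which the bulky silyl chloride takes the primary neopentyl hydroxyl first and the smaller, later acid-labile TES group then caps the hindered secondary hydroxyl, which also blocks relactonisation.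

Step 3
Reactants: 4 (2R)-4-(tert-butyldiphenylsilyloxy)-N-methoxy-N,3,3-trimethyl-2-(triethylsilyloxy)butanamide
Product: 5 (2R)-4-(tert-butyldiphenylsilyloxy)-3,3-dimethyl-2-(triethylsilyloxy)butanal
Conditions: i-Bu2AlH, THF, −78 °C; Rochelle salt work-up
Reagents that add atoms: none
Why: Weinreb amide reduction stops at the aldehyde because the chelated tetrahedral aluminate survives until work-up, and the α-silyloxy centre should not epimerise at this temperature.

Step 4
Reactants: 6 ethyl 3-methylbut-2-enoate
Product: 7 (1Z)-1-ethoxy-3-methyl-1-(trimethylsilyloxy)buta-1,3-diene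
Conditions: LiN(i-Pr)2, THF, −78 °C; Me3SiCl, −78 °C → rt; distillation
Reagents that add atoms: chlorotrimethylsilane, C[Si](C)(C)Cl
Why: Kinetic γ-deprotonation of the enoate to the extended lithium dienolate and O-silylation is the standard silyl ketene acetal formation; the ketene acetal geometry is lost in the next step.

Step 5
Reactants: 5 (2R)-4-(tert-butyldiphenylsilyloxy)-3,3-dimethyl-2-(triethylsilyloxy)butanal; 7 (1Z)-1-ethoxy-3-methyl-1-(trimethylsilyloxy)buta-1,3-diene
Product: 8 ethyl (2E,5S,6R)-8-(tert-butyldiphenylsilyloxy)-5-hydroxy-3,7,7-trimethyl-6-(triethylsilyloxy)oct-2-enoate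
Conditions: BF3·OEt2, CH2Cl2/Et2O, −78 °C; aqueous NaHCO3
Reagents that add atoms: none
Why: Vinylogous Mukaiyama aldol reaction through an open transition state, in which the non-chelating Lewis acid and the α-silyloxy group enforce Felkin–Anh (Cornforth) attack anti to the quaternary carbon to set C2 (anti to the C3 oxygen), and the s-trans dienolate should give the (E)-enoate.

Step 6
Reactants: 8 ethyl (2E,5S,6R)-8-(tert-butyldiphenylsilyloxy)-5-hydroxy-3,7,7-trimethyl-6-(triethylsilyloxy)oct-2-enoate
Product: 10 acetonide of the C2/C3 diol with the C5 TBDPS ether, via diol 9 (not isolated)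
Conditions: CSA (cat.), MeOH, 0 °C; concentrate; 2,2-dimethoxypropane, acetone, rt
Reagents that add atoms: 2,2-dimethoxypropane, COC(C)(C)OC
Why: Acid methanolysis removes only the secondary TES ether (the primary neopentyl TBDPS ether is far more acid-stable) and transketalisation closes the cis-dioxolane of the anti-diol, so no hydroxyl is left to add to the later enone.

Step 7
Reactants: 10 acetonide TBDPS ether
Product: 11 ethyl (2E)-4-[(4S,5R)-5-(1-hydroxy-2-methylpropan-2-yl)-2,2-dimethyl-1,3-dioxolan-4-yl]-3-methylbut-2-enoate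
Conditions: Bu4NF, THF, rt
Reagents that add atoms: none
Why: Fluoride-mediated cleavage of the silyl ether; the acetonide and the hindered enoate are inert.

Step 8
Reactants: 11 ethyl (2E)-4-[(4S,5R)-5-(1-hydroxy-2-methylpropan-2-yl)-2,2-dimethyl-1,3-dioxolan-4-yl]-3-methylbut-2-enoate
Product: 12 ethyl (2E)-4-[(4S,5R)-2,2-dimethyl-5-(2-methyl-1-oxopropan-2-yl)-1,3-dioxolan-4-yl]-3-methylbut-2-enoate
Conditions: Dess–Martin periodinane, NaHCO3, CH2Cl2, 0 °C → rt
Reagents that add atoms: none
Why: Dess–Martin oxidation of the neopentyl primary alcohol gives a non-enolisable aldehyde that cannot epimerise or eliminate.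

Step 9
Reactants: 12 ethyl (2E)-4-[(4S,5R)-2,2-dimethyl-5-(2-methyl-1-oxopropan-2-yl)-1,3-dioxolan-4-yl]-3-methylbut-2-enoate; 13 diethyl (2-oxobutyl)phosphonate
Product: 14 ethyl (2E)-4-[(4S,5R)-2,2-dimethyl-5-[(3E)-2-methyl-5-oxohept-3-en-2-yl]-1,3-dioxolan-4-yl]-3-methylbut-2-enoate
Conditions: Ba(OH)2, THF/H2O (40:1), rt
Reagents that add atoms: none
Why: Horner–Wadsworth–Emmons olefination with a β-ketophosphonate under mild hydroxide conditions is reliable for hindered aldehydes and gives the (E)-enone (C5=C6).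

Step 10
Reactants: 14 ethyl (2E)-4-[(4S,5R)-2,2-dimethyl-5-[(3E)-2-methyl-5-oxohept-3-en-2-yl]-1,3-dioxolan-4-yl]-3-methylbut-2-enoate
Product: 15 ethyl (2E)-4-[(4S,5R)-5-[(3E,5Z)-5-(tert-butyldimethylsilyloxy)-2-methylhepta-3,5-dien-2-yl]-2,2-dimethyl-1,3-dioxolan-4-yl]-3-methylbut-2-enoate
Conditions: TBSOTf, Et3N, CH2Cl2, 0 °C
Reagents that add atoms: tert-butyldimethylsilyl triflate, CC(C)(C)[Si](C)(C)OS(=O)(=O)C(F)(F)F
Why: Soft enolisation with silyl triflate and amine, in which C8 is the only enolisable position because C4 is quaternary, and ethyl ketones should give mainly the (Z)-enol ether with the methyl outside the diene.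

Step 11
Reactants: 15 ethyl (2E)-4-[(4S,5R)-5-[(3E,5Z)-5-(tert-butyldimethylsilyloxy)-2-methylhepta-3,5-dien-2-yl]-2,2-dimethyl-1,3-dioxolan-4-yl]-3-methylbut-2-enoate
Product: 16 trans-fused adduct with C9 ethyl ester, C6=C7 TBS enol ether, C8 and C10 methyls and 2,3-acetonide
Conditions: toluene (0.01 M), BHT (cat.), Et3N (trace), 180 °C, sealed tube
Reagents that add atoms: none
Why: This is a concerted, suprafacial thermal [4+2] cycloaddition between the electron-rich (E,Z)-2-silyloxydiene C5=C6–C7(OTBS)=C8 and the (E)-enoate C9=C10, the closest known type being the type 1 intramolecular Diels–Alder reaction of 1,7,9-decatrienes carrying a 2-silyloxydiene. Ring B (C5–C10) is the six-membered ring made by the cycloaddition itself through the bonds C5–C10 and C8–C9, and ring A closes in the same event as a fused six-membered ring because the C1–C4 tether links the diene terminus C5 to the dienophile carbon C10. The trans relation of H5 and the C10 methyl follows from the ester-endo transition state with a chair-like tether on the (E)-diene, C9 from suprafacial retention of the (E)-enoate geometry (ester cis to the C10 methyl), and C8 from the (Z)-enol ether (methyl outside, ending cis to the ester; this centre is erased later). The diene face is chosen by the C2/C3 acetonide, since only one chair places the C2 oxygen equatorial, away from the axial C4 methyl and the C10 methyl, so the new centres form anti to it. The step needs endo (trans-fusion) and facial selectivity, which the two E geometries, the gem-dimethyl group next to the diene (which also speeds closure) and the cis-fused dioxolane should secure, while the tether fixes the regiochemistry.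

Step 12
Reactants: 16 trans-fused adduct with C9 ethyl ester
Product: 17 C11 primary alcohol with C6=C7 TBS enol ether and 2,3-acetonide
Conditions: LiAlH4, Et2O, 0 °C
Reagents that add atoms: none
Why: Hydride reduction of the hindered ester to the primary alcohol; silyl enol ether and acetonide are inert to LiAlH4.

Step 13
Reactants: 17 C11 primary alcohol
Product: 18 C9 aldehyde with C6=C7 TBS enol ether and 2,3-acetonide
Conditions: Dess–Martin periodinane, pyridine, CH2Cl2, 0 °C → rt
Reagents that add atoms: none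
Why: Dess–Martin oxidation buffered with pyridine should spare the acid-sensitive enol ether and leave the equatorial aldehyde at C9 unepimerised.

Step 14
Reactants: 18 C9 aldehyde
Product: 19 C9 vinyl compound (C11=C12) with C6=C7 TBS enol ether and 2,3-acetonide
Conditions: Ph3PCH3Br, KN(SiMe3)2, THF, 0 °C; then 18, −78 → 0 °C
Reagents that add atoms: methyltriphenylphosphonium bromide, C[P+](c1ccccc1)(c1ccccc1)c1ccccc1.[Br-]
Why: Wittig methylenation with the small non-stabilised ylide is fast at low temperature, so the C9 centre α to the aldehyde should not epimerise.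

Step 15
Reactants: 19 C9 vinyl compound with C6=C7 TBS enol ether
Product: 21 C7 ketone with equatorial C8 methyl, via axial-methyl ketone 20 (not isolated)
Conditions: Bu4NF, THF, 0 °C → rt; then K2CO3, MeOH, rt
Reagents that add atoms: none
Why: Fluoride cleaves the silyl enol ether with protonation at C6, and base equilibration then moves the C8 methyl out of the axial position (syn-diaxial to the C10 methyl) into the equatorial one, which puts C8–H axial for the next step.

Step 16
Reactants: 21 C7 ketone with equatorial C8 methyl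
Product: 22 C7=C8 enol triflate with C9 vinyl group and 2,3-acetonide
Conditions: Tf2O, 2,6-di-tert-butyl-4-methylpyridine, CH2Cl2, 0 °C → rt
Reagents that add atoms: triflic anhydride, O=S(=O)(OS(=O)(=O)C(F)(F)F)C(F)(F)F
Why: Enol triflate formation under thermodynamic conditions (O-triflation, then loss of the axial tertiary C8 proton) should give the more substituted, tetrasubstituted C7=C8 triflate.

Step 17
Reactants: 22 C7=C8 enol triflate
Product: 23 2,3-acetonide of the 9-vinyl decal-7-ene
Conditions: Pd(OAc)2 (cat.), PPh3, n-Bu3N, HCO2H, DMF, 60 °C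
Reagents that add atoms: none
Why: Palladium-catalysed formate reduction of an enol triflate (oxidative addition, formate exchange, decarboxylation, reductive elimination) replaces OTf by H without moving the double bond.

Step 18
Reactants: 23 2,3-acetonide of the 9-vinyl decal-7-ene; 24 (E)-3-iodobut-2-en-1-ol
Product: 26 (13E)-2,3-O-isopropylidene-labda-7,13-diene-2,3,15-triol, via B-alkyl-9-BBN borane 25 (not isolated)
Conditions: 9-BBN dimer, THF, rt; then 24, PdCl2(dppf) (cat.), AsPh3, aqueous K3PO4, DMF, rt
Reagents that add atoms: none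
Why: 9-BBN hydroborates only the monosubstituted vinyl group (boron at C12) and not the trisubstituted ring olefin, and the B-alkyl Suzuki–Miyaura coupling with the vinyl iodide proceeds with retention to give the 13E olefin.

Step 19
Reactants: 26 (13E)-2,3-O-isopropylidene-labda-7,13-diene-2,3,15-triol
Product: 27 (2S,3R,5S,9R,10S,13E)-labda-7,13-diene-2,3,15-triol
Conditions: PPTS, MeOH, 50 °C
Reagents that add atoms: none
Why: Mild acid-catalysed transketalisation removes the acetonide under conditions that trisubstituted olefins and primary allylic alcohols tolerate.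

Step 20
Reactants: 27 (2S,3R,5S,9R,10S,13E)-labda-7,13-diene-2,3,15-triol
Product: 28 (2S,3R,5S,9R,10S,13E)-3-hydroxylabda-7,13-diene-2,15-diyl diacetate
Conditions: Ac2O (2.2 equiv), pyridine, CH2Cl2, 0 °C
Reagents that add atoms: acetic anhydride, CC(=O)OC(C)=O
Why: Sterically differentiated acylation, in which the primary allylic C15 hydroxyl and the equatorial C2 hydroxyl react while the axial C3 hydroxyl next to the gem-dimethyl carbon should remain free.

**Compound list**

1 | (R)-pantolactone | CC1(C)COC(=O)[C@@H]1O | starting material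
2 | (2R)-2,4-dihydroxy-N-methoxy-N,3,3-trimethylbutanamide | CON(C)C(=O)[C@H](O)C(C)(C)CO | intermediate
3 | (2R)-4-(tert-butyldiphenylsilyloxy)-2-hydroxy-N-methoxy-N,3,3-trimethylbutanamide | CON(C)C(=O)[C@H](O)C(C)(C)CO[Si](c1ccccc1)(c1ccccc1)C(C)(C)C | intermediate (not isolated)
4 | (2R)-4-(tert-butyldiphenylsilyloxy)-N-methoxy-N,3,3-trimethyl-2-(triethylsilyloxy)butanamide | CON(C)C(=O)[C@H](O[Si](CC)(CC)CC)C(C)(C)CO[Si](c1ccccc1)(c1ccccc1)C(C)(C)C | intermediate
5 | (2R)-4-(tert-butyldiphenylsilyloxy)-3,3-dimethyl-2-(triethylsilyloxy)butanal | O=C[C@H](O[Si](CC)(CC)CC)C(C)(C)CO[Si](c1ccccc1)(c1ccccc1)C(C)(C)C | intermediate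
6 | ethyl 3-methylbut-2-enoate | CCOC(=O)C=C(C)C | starting material
7 | (1Z)-1-ethoxy-3-methyl-1-(trimethylsilyloxy)buta-1,3-diene | C=C(C)/C=C(/OCC)O[Si](C)(C)C | intermediate
8 | ethyl (2E,5S,6R)-8-(tert-butyldiphenylsilyloxy)-5-hydroxy-3,7,7-trimethyl-6-(triethylsilyloxy)oct-2-enoate | CCOC(=O)/C=C(\C)C[C@H](O)[C@H](O[Si](CC)(CC)CC)C(C)(C)CO[Si](c1ccccc1)(c1ccccc1)C(C)(C)C | intermediate
9 | ethyl (2E,5S,6R)-8-(tert-butyldiphenylsilyloxy)-5,6-dihydroxy-3,7,7-trimethyloct-2-enoate | CCOC(=O)/C=C(\C)C[C@H](O)[C@H](O)C(C)(C)CO[Si](c1ccccc1)(c1ccccc1)C(C)(C)C | intermediate (not isolated)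
10 | ethyl (2E)-4-[(4S,5R)-5-[1-(tert-butyldiphenylsilyloxy)-2-methylpropan-2-yl]-2,2-dimethyl-1,3-dioxolan-4-yl]-3-methylbut-2-enoate | CCOC(=O)/C=C(\C)C[C@@H]1OC(C)(C)O[C@@H]1C(C)(C)CO[Si](c1ccccc1)(c1ccccc1)C(C)(C)C | intermediate
11 | ethyl (2E)-4-[(4S,5R)-5-(1-hydroxy-2-methylpropan-2-yl)-2,2-dimethyl-1,3-dioxolan-4-yl]-3-methylbut-2-enoate | CCOC(=O)/C=C(\C)C[C@@H]1OC(C)(C)O[C@@H]1C(C)(C)CO | intermediate
12 | ethyl (2E)-4-[(4S,5R)-2,2-dimethyl-5-(2-methyl-1-oxopropan-2-yl)-1,3-dioxolan-4-yl]-3-methylbut-2-enoate | CCOC(=O)/C=C(\C)C[C@@H]1OC(C)(C)O[C@@H]1C(C)(C)C=O | intermediate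
13 | diethyl (2-oxobutyl)phosphonate | CCC(=O)CP(=O)(OCC)OCC | starting material
14 | ethyl (2E)-4-[(4S,5R)-2,2-dimethyl-5-[(3E)-2-methyl-5-oxohept-3-en-2-yl]-1,3-dioxolan-4-yl]-3-methylbut-2-enoate | CCOC(=O)/C=C(\C)C[C@@H]1OC(C)(C)O[C@@H]1C(C)(C)/C=C/C(=O)CC | intermediate
15 | ethyl (2E)-4-[(4S,5R)-5-[(3E,5Z)-5-(tert-butyldimethylsilyloxy)-2-methylhepta-3,5-dien-2-yl]-2,2-dimethyl-1,3-dioxolan-4-yl]-3-methylbut-2-enoate (cycloaddition precursor) | CCOC(=O)/C=C(\C)C[C@@H]1OC(C)(C)O[C@@H]1C(C)(C)/C=C/C(O[Si](C)(C)C(C)(C)C)=C/C | intermediate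
16 | cycloadduct: trans-decal-6-ene with C9 CO2Et, C7 OTBS enol ether, 2,3-acetonide; C8-Me, C9-CO2Et and C10-Me on one face, H5 and both acetonide oxygens on the other; C2, C3, C5, C9, C10 as in 28 | CCOC(=O)[C@@H]1[C@H](C)C(O[Si](C)(C)C(C)(C)C)=C[C@@H]2C(C)(C)[C@H]3OC(C)(C)O[C@H]3C[C@@]12C | intermediate
17 | C11 primary alcohol of 16 (C9-CH2OH) | OC[C@@H]1[C@H](C)C(O[Si](C)(C)C(C)(C)C)=C[C@@H]2C(C)(C)[C@H]3OC(C)(C)O[C@H]3C[C@@]12C | intermediate
18 | C9 aldehyde (C9-CHO) with C6=C7 TBS enol ether and 2,3-acetonide | O=C[C@@H]1[C@H](C)C(O[Si](C)(C)C(C)(C)C)=C[C@@H]2C(C)(C)[C@H]3OC(C)(C)O[C@H]3C[C@@]12C | intermediate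
19 | C9 vinyl compound (C11=C12) with C6=C7 TBS enol ether and 2,3-acetonide | C=C[C@@H]1[C@H](C)C(O[Si](C)(C)C(C)(C)C)=C[C@@H]2C(C)(C)[C@H]3OC(C)(C)O[C@H]3C[C@@]12C | intermediate
20 | C7 ketone, C8 methyl axial (cis to the C9 vinyl group) | C=C[C@@H]1[C@H](C)C(=O)C[C@@H]2C(C)(C)[C@H]3OC(C)(C)O[C@H]3C[C@@]12C | intermediate (not isolated)
21 | C7 ketone, C8 methyl equatorial (trans to the C9 vinyl group) | C=C[C@@H]1[C@@H](C)C(=O)C[C@@H]2C(C)(C)[C@H]3OC(C)(C)O[C@H]3C[C@@]12C | intermediate
22 | C7=C8 enol triflate with C9 vinyl group and 2,3-acetonide | C=C[C@@H]1C(C)=C(OS(=O)(=O)C(F)(F)F)C[C@@H]2C(C)(C)[C@H]3OC(C)(C)O[C@H]3C[C@@]12C | intermediate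
23 | 2,3-(isopropylidenedioxy)-4,4,8,10-tetramethyl-9-vinyl-trans-decal-7-ene, ring centres as in 28 | C=C[C@@H]1C(C)=CC[C@@H]2C(C)(C)[C@H]3OC(C)(C)O[C@H]3C[C@@]12C | intermediate
24 | (E)-3-iodobut-2-en-1-ol | OC/C=C(\C)I | starting material
25 | B-alkyl-9-BBN borane (boron on C12) derived from 23 | C1CCC2CCCC1B2CC[C@@H]1C(C)=CC[C@@H]2C(C)(C)[C@H]3OC(C)(C)O[C@H]3C[C@@]12C | intermediate (not isolated)
26 | (13E)-2,3-O-isopropylidene-labda-7,13-diene-2,3,15-triol, ring centres as in 28 | OC/C=C(\C)CC[C@@H]1C(C)=CC[C@@H]2C(C)(C)[C@H]3OC(C)(C)O[C@H]3C[C@@]12C | intermediate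
27 | (2S,3R,5S,9R,10S,13E)-labda-7,13-diene-2,3,15-triol | OC/C=C(\C)CC[C@@H]1C(C)=CC[C@@H]2C(C)(C)[C@@H](O)[C@@H](O)C[C@@]12C | intermediate
28 | (2S,3R,5S,9R,10S,13E)-3-hydroxylabda-7,13-diene-2,15-diyl diacetate (CNP0254679.1) | CC(=O)OC/C=C(\C)CC[C@@H]1C(C)=CC[C@@H]2C(C)(C)[C@@H](O)[C@@H](OC(C)=O)C[C@@]12C | target

**Count and risks**

Total step count: 20. Longest linear sequence: 19 steps (steps 1–3 and 5–20 from (R)-pantolactone; step 4 prepares the dienolate).

Steps most likely to fail:

1. Step 11. The cycloaddition joins a neopentyl diene terminus to a β,β-disubstituted enoate in the electronically less favoured orientation, so it may be too slow, with desilylation of the dienol ether on long heating. Endo selectivity may also be eroded by the C7 silyloxy group, giving cis-fused material. Fallback: set out from triene 15. Reduction of the ester with i-Bu2AlH at −78 °C (the silyl dienol ether tolerates hydride) would give the (E)-allylic alcohol F1. MnO2 would oxidise it to the (E)-enal F2, a much better dienophile, which would be cyclised with Me2AlCl at low temperature or in toluene at about 110 °C. Aldehyde-activated trienes are known to react faster and with higher endo preference. The adduct is aldehyde 18, where the route is rejoined; steps 12 and 13 are then not needed.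

2. Step 16. Proton loss from the O-triflated ketone may go toward C6 instead of C8, which after reduction would give the C6=C7 regioisomer. Fallback: set out from ketone 21. LiBH(s-Bu)3 should attack from the equatorial direction and give the axial C7 alcohol F3. POCl3 in pyridine would then eliminate anti-periplanar through the axial, tertiary C8–H (Zaitsev orientation) to give diene 23 directly, where the route is rejoined; step 17 is then not needed.

3. Step 5. Two selectivities are asked of one reaction: facial control at C2 may be incomplete, and part of the material may form with the (Z)-enoate geometry and be lost by lactonisation. Fallback: set out from aldehyde 5. BF3·OEt2-promoted addition of allenyltributylstannane (same Felkin control, no olefin geometry at stake) would give the homopropargylic alcohol F4. The TES removal and acetonide formation of step 6 would give the alkyne acetonide F5. Syn-specific Zr-catalysed methylalumination of the terminal alkyne (Me3Al, Cp2ZrCl2 cat., CH2Cl2) and trapping of the alkenylalane with ethyl chloroformate would then give the (E)-enoate with its geometry fixed by the mechanism. This is compound 10, where the route is rejoined.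

Further compounds
F1 | step 11 | (2E)-4-[(4S,5R)-5-[(3E,5Z)-5-(tert-butyldimethylsilyloxy)-2-methylhepta-3,5-dien-2-yl]-2,2-dimethyl-1,3-dioxolan-4-yl]-3-methylbut-2-en-1-ol | OC/C=C(\C)C[C@@H]1OC(C)(C)O[C@@H]1C(C)(C)/C=C/C(O[Si](C)(C)C(C)(C)C)=C/C
F2 | step 11 | (2E)-4-[(4S,5R)-5-[(3E,5Z)-5-(tert-butyldimethylsilyloxy)-2-methylhepta-3,5-dien-2-yl]-2,2-dimethyl-1,3-dioxolan-4-yl]-3-methylbut-2-enal | O=C/C=C(\C)C[C@@H]1OC(C)(C)O[C@@H]1C(C)(C)/C=C/C(O[Si](C)(C)C(C)(C)C)=C/C
F3 | step 16 | axial C7 alcohol of the 9-vinyl decalin (C7-OH on the face of H5, C8 methyl equatorial, 2,3-acetonide) | C=C[C@@H]1[C@@H](C)[C@@H](O)C[C@@H]2C(C)(C)[C@H]3OC(C)(C)O[C@H]3C[C@@]12C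
F4 | step 5 | (4S,5R)-7-(tert-butyldiphenylsilyloxy)-6,6-dimethyl-5-(triethylsilyloxy)hept-1-yn-4-ol | C#CC[C@H](O)[C@H](O[Si](CC)(CC)CC)C(C)(C)CO[Si](c1ccccc1)(c1ccccc1)C(C)(C)C
F5 | step 5 | (4S,5R)-5-[1-(tert-butyldiphenylsilyloxy)-2-methylpropan-2-yl]-2,2-dimethyl-4-(prop-2-yn-1-yl)-1,3-dioxolane | C#CC[C@@H]1OC(C)(C)O[C@@H]1C(C)(C)CO[Si](c1ccccc1)(c1ccccc1)C(C)(C)C
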